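**Plan**

- Numbering: C1 bears C7H2–OSO3H, C2 and C3 bear Br, C4 bears OSO3H, C5 bears OH, C6 is CH.
- Retrosynthesis: cut the two S–O bonds (at O4 and O7) and the C3–Br bond, take C7 back to a methyl ester, then open the benzene ring at C2–C3 and C6–C1 after restoring an ethano bridge across C3/C6.
- Enabling feature: C3–C4(O)–C5(O)–C6 is a symmetric 2,3-dioxygenated 1,3-diene unit and C1(C7)–C2(Br) is a 3-bromopropiolate unit, so the benzene ring, the only ring, can come from one cycloaddition/cycloreversion.
- Forward: the bis(silyl) dienol ether of cyclohexane-1,2-dione and methyl 3-bromopropiolate are made separately and joined in the ring-forming step. Then O4 is unmasked, C3 brominated, O4 sulfated, the ester reduced, O7 sulfated, and O5 unmasked.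
- Stereochemistry: the target has no stereocentre, and the bridgehead centres of the bicyclic intermediate vanish on aromatisation. The regiochemical questions (O4 versus O5, C3 versus C6) are settled by the ester para to O4.

Key step: step 3

Remark: the target is drawn as the free bis(hydrogen sulfate). The material is carried as potassium salts and protonated only in the last operation; the free acid is expected to need cold, alcohol-free handling.

**Step 1**
Reactants: 1 cyclohexane-1,2-dione; 2 tert-butyldimethylsilyl trifluoromethanesulfonate
Product: 4 2,3-bis(tert-butyldimethylsilyloxy)cyclohexa-1,3-diene, via 2-(tert-butyldimethylsilyloxy)cyclohex-2-en-1-one 3 (not isolated)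
Conditions: TBSOTf (2.2 equiv in all), Et3N (3 equiv), CH2Cl2, 0 °C → rt
Reagents that add atoms: tert-butyldimethylsilyl trifluoromethanesulfonate (second equivalent of 2), CC(C)(C)[Si](C)(C)OS(=O)(=O)C(F)(F)F
Why: One-pot double silyl enol ether formation, in which the first equivalent of triflate caps the enol form of the dione to give enone 3 and the second activates the remaining carbonyl so that triethylamine removes the α′-proton (soft enolisation), should give the symmetric 2,3-bis(silyloxy)-1,3-diene with one silyl group on each oxygen.

**Step 2**
Reactants: 5 methyl propiolate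
Product: 6 methyl 3-bromopropiolate
Conditions: NBS (1.1 equiv), AgNO3 (10 mol %), acetone, rt
Reagents that add atoms: N-bromosuccinimide, O=C1CCC(=O)N1Br
Why: AgNO3-catalysed electrophilic bromination of the terminal alkyne C–H through an alkynylsilver intermediate is the standard preparation of 3-bromopropiolates.

**Step 3**
Reactants: 4 2,3-bis(tert-butyldimethylsilyloxy)cyclohexa-1,3-diene; 6 methyl 3-bromopropiolate
Product: 8 methyl 2-bromo-4,5-bis(tert-butyldimethylsilyloxy)benzoate, via bicyclo[2.2.2]octadiene adduct 7 (not isolated)
Conditions: 1,2-dichlorobenzene, 100 °C, then 180 °C, sealed tube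
Reagents that add atoms: none
Why: A concerted, normal-electron-demand [4+2] cycloaddition (Diels–Alder) joins the s-cis-locked, electron-rich diene 4 to the electron-poor bromoalkynoate 6, forming the C2–C3 and C6–C1 bonds in one suprafacial event and closing the new six-membered carbocycle as one ring of the bicyclo[2.2.2]octadiene 7. On further heating 7 undergoes a retro-[4+2] that expels its saturated two-carbon bridge as ethene, so the benzene ring appears without an oxidant; the pair of events is the Alder–Rickert reaction, well known for alkoxy- and silyloxycyclohexadienes with acetylenic esters, and 3-bromopropiolates are established dienophiles. No stereocentre survives, because the two bridgehead centres of racemic 7 are erased on aromatisation. Regiochemistry is not at stake because the diene is symmetric about the axis through its central C–C bond, so both orientations of the unsymmetrical alkyne give the same arene. The fragmentation is chemoselective because only the ethano bridge can leave as a stable closed-shell molecule, with aromatisation as the driving force. The silyloxy groups sit on the internal diene carbons, away from the bond-forming termini, and the tert-butyldimethylsilyl ethers should survive to give 8 as a chromatographable bis(silyl) ether with C7 at the ester level, the C2 bromine and both oxygens in place.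

**Step 4**
Reactants: 8 methyl 2-bromo-4,5-bis(tert-butyldimethylsilyloxy)benzoate
Product: 9 methyl 2-bromo-5-(tert-butyldimethylsilyloxy)-4-hydroxybenzoate
Conditions: K2CO3 (1.0 equiv), MeOH–THF, 0 °C; then AcOH
Reagents that add atoms: none
Why: Base-mediated methanolysis of aryl silyl ethers is fastest for the silyl group on the best phenoxide leaving group, here O4 para to the ester, and the resulting O4 phenoxide both retards cleavage of the neighbouring O5 silyl ether and is the thermodynamic sink of any 1,4-silyl shift, so one equivalent of base should stop at the mono-phenol.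

**Step 5**
Reactants: 9 methyl 2-bromo-5-(tert-butyldimethylsilyloxy)-4-hydroxybenzoate
Product: 10 methyl 2,3-dibromo-5-(tert-butyldimethylsilyloxy)-4-hydroxybenzoate
Conditions: NBS (1.05 equiv), i-Pr2NH (10 mol %), CH2Cl2, 0 °C → rt, dark
Reagents that add atoms: N-bromosuccinimide, O=C1CCC(=O)N1Br
Why: Amine-mediated ortho-bromination of a phenol (electrophilic aromatic substitution) should place bromine at C3, since the only free phenol, O4–H, has its para position blocked by the ester and its other ortho position by the silyloxy group, while C6 lies next to the ester and a silyl ether and is far less activated.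

**Step 6**
Reactants: 10 methyl 2,3-dibromo-5-(tert-butyldimethylsilyloxy)-4-hydroxybenzoate
Product: 11 potassium 2,3-dibromo-6-(tert-butyldimethylsilyloxy)-4-(methoxycarbonyl)phenyl sulfate
Conditions: SO3·pyridine (3 equiv), pyridine, 45 °C; then aq KHCO3
Reagents that add atoms: sulfur trioxide–pyridine complex, [O-]S(=O)(=O)[n+]1ccccc1; potassium hydrogencarbonate, [K+].OC([O-])=O
Why: O-sulfonation of a phenol with the sulfur trioxide–pyridine complex followed by cation exchange is the standard aryl sulfate synthesis, and doing it at the ester stage keeps O4–H the most acidic site and ensures that no para-hydroxybenzyl alcohol or sulfate, prone to quinone methide formation, is ever present.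

**Step 7**
Reactants: 11 potassium 2,3-dibromo-6-(tert-butyldimethylsilyloxy)-4-(methoxycarbonyl)phenyl sulfate
Product: 12 potassium 2,3-dibromo-6-(tert-butyldimethylsilyloxy)-4-(hydroxymethyl)phenyl sulfate
Conditions: LiBH4 (2.5 equiv), THF, 0 °C → rt; H2O, then aq KCl wash
Reagents that add atoms: none
Why: Lithium borohydride reduces the methyl ester to the primary alcohol (hydride reduction), while the anionic sulfate monoester, the aryl bromides and the aryl silyl ether are inert to it.

**Step 8**
Reactants: 12 potassium 2,3-dibromo-6-(tert-butyldimethylsilyloxy)-4-(hydroxymethyl)phenyl sulfate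
Product: 13 dipotassium 2,3-dibromo-6-(tert-butyldimethylsilyloxy)-4-[(sulfonatooxy)methyl]phenyl sulfate
Conditions: SO3·pyridine (2 equiv), DMF, 0 °C → rt; then aq KHCO3
Reagents that add atoms: sulfur trioxide–pyridine complex, [O-]S(=O)(=O)[n+]1ccccc1; potassium hydrogencarbonate, [K+].OC([O-])=O
Why: O-sulfonation of the unhindered primary benzylic alcohol with the sulfur trioxide–pyridine complex is fast at room temperature, and the para substituent being a sulfate instead of a free phenol keeps the new benzylic sulfate from ionising.

**Step 9**
Reactants: 13 dipotassium 2,3-dibromo-6-(tert-butyldimethylsilyloxy)-4-[(sulfonatooxy)methyl]phenyl sulfate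
Product: 15 2,3-dibromo-5-hydroxy-4-(sulfooxy)benzyl hydrogen sulfate, via tripotassium phenoxide salt 14 (not isolated)
Conditions: KOH (1.1 equiv), THF–H2O, 0 °C → rt; then HCl (3.1 equiv), H2O, 0 °C; freeze-dry, extract into cold MeCN, filter
Reagents that add atoms: none
Why: Hydroxide cleaves the aryl silyl ether by attack at silicon without touching the base-stable sulfate monoesters, and cold mineral acid then protonates the phenoxide and both sulfates in an alcohol-free medium, which avoids benzylic solvolysis.

**Compound list**

1 | cyclohexane-1,2-dione | O=C1CCCCC1=O | starting material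
2 | tert-butyldimethylsilyl trifluoromethanesulfonate | CC(C)(C)[Si](C)(C)OS(=O)(=O)C(F)(F)F | starting material
3 | 2-(tert-butyldimethylsilyloxy)cyclohex-2-en-1-one | O=C1CCCC=C1O[Si](C)(C)C(C)(C)C | intermediate
4 | 2,3-bis(tert-butyldimethylsilyloxy)cyclohexa-1,3-diene | CC(C)(C)[Si](C)(C)OC1=CCCC=C1O[Si](C)(C)C(C)(C)C | intermediate
5 | methyl propiolate | C#CC(=O)OC | starting material
6 | methyl 3-bromopropiolate | COC(=O)C#CBr | intermediate
7 | methyl 3-bromo-5,6-bis(tert-butyldimethylsilyloxy)bicyclo[2.2.2]octa-2,5-diene-2-carboxylate (racemic) | COC(=O)C1=C(Br)C2CCC1C(O[Si](C)(C)C(C)(C)C)=C2O[Si](C)(C)C(C)(C)C | intermediate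
8 | methyl 2-bromo-4,5-bis(tert-butyldimethylsilyloxy)benzoate | COC(=O)c1cc(O[Si](C)(C)C(C)(C)C)c(O[Si](C)(C)C(C)(C)C)cc1Br | intermediate
9 | methyl 2-bromo-5-(tert-butyldimethylsilyloxy)-4-hydroxybenzoate | COC(=O)c1cc(O[Si](C)(C)C(C)(C)C)c(O)cc1Br | intermediate
10 | methyl 2,3-dibromo-5-(tert-butyldimethylsilyloxy)-4-hydroxybenzoate | COC(=O)c1cc(O[Si](C)(C)C(C)(C)C)c(O)c(Br)c1Br | intermediate
11 | potassium 2,3-dibromo-6-(tert-butyldimethylsilyloxy)-4-(methoxycarbonyl)phenyl sulfate | COC(=O)c1cc(O[Si](C)(C)C(C)(C)C)c(OS(=O)(=O)[O-])c(Br)c1Br.[K+] | intermediate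
12 | potassium 2,3-dibromo-6-(tert-butyldimethylsilyloxy)-4-(hydroxymethyl)phenyl sulfate | OCc1cc(O[Si](C)(C)C(C)(C)C)c(OS(=O)(=O)[O-])c(Br)c1Br.[K+] | intermediate
13 | dipotassium 2,3-dibromo-6-(tert-butyldimethylsilyloxy)-4-[(sulfonatooxy)methyl]phenyl sulfate | [O-]S(=O)(=O)OCc1cc(O[Si](C)(C)C(C)(C)C)c(OS(=O)(=O)[O-])c(Br)c1Br.[K+].[K+] | intermediate
14 | tripotassium 2,3-dibromo-6-oxido-4-[(sulfonatooxy)methyl]phenyl sulfate | [O-]S(=O)(=O)OCc1cc([O-])c(OS(=O)(=O)[O-])c(Br)c1Br.[K+].[K+].[K+] | intermediate
15 | 2,3-dibromo-5-hydroxy-4-(sulfooxy)benzyl hydrogen sulfate | O=S(=O)(O)OCc1cc(O)c(OS(=O)(=O)O)c(Br)c1Br | target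

**Count and risks**

Total steps: 9. Longest linear sequence: 8 steps (steps 1 and 3 to 9, from cyclohexane-1,2-dione); the bromoalkyne branch is one step.

Step 3. The bromoalkyne may polymerise or lose bromine before it is consumed at the temperature the cycloaddition needs, or the ethene extrusion may stall at the bicyclic stage. The fallback sets out from 4 and replaces the halogenated dienophile by commercial, thermally robust methyl 3-(trimethylsilyl)propiolate. Heating the two under the same regime should give methyl 5,6-bis(tert-butyldimethylsilyloxy)-3-(trimethylsilyl)bicyclo[2.2.2]octa-2,5-diene-2-carboxylate F1, which loses ethene to methyl 4,5-bis(tert-butyldimethylsilyloxy)-2-(trimethylsilyl)benzoate F2. Ipso-bromodesilylation with NBS in MeCN, favoured because the silicon-bearing carbon is para to the O5 silyl ether, then puts bromine on C2 and rejoins the route at 8.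

Step 4. Cleavage may run on to the catechol, or discrimination between the two silyl ethers may be incomplete, giving a mixture of mono-phenols. The fallback sets out from 8 and differentiates the oxygens by sterics after bromination instead of by electronics before it. Both silyl groups are removed (KHF2, MeOH) to give methyl 2-bromo-4,5-dihydroxybenzoate F3. Bromination with NBS in MeCN, expected at C3 (ortho to O4–H and meta to the ester) rather than at C6 (ortho to the ester), gives methyl 2,3-dibromo-4,5-dihydroxybenzoate F4. One equivalent of TBSCl with imidazole in DMF should then leave the silyl group on O5, the oxygen not flanked by bromine and the less acidic one, which rejoins the route at 10.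

Step 6. Sulfation of the hindered, electron-poor phenol may be slow enough for the silyl group to shift from O5 to O4, so that sulfur ends up on the wrong oxygen and an inseparable mixture of salts results. The fallback sets out from 10 and introduces the sulfate as a neutral, chromatographable diester. 2,2,2-Trichloroethyl chlorosulfate with Et3N and DMAP in THF at 0 °C should give methyl 2,3-dibromo-5-(tert-butyldimethylsilyloxy)-4-[(2,2,2-trichloroethoxy)sulfonyloxy]benzoate F5, which can be freed of any regioisomer on silica. Zn dust and ammonium formate in MeOH then remove the trichloroethyl group by reductive fragmentation, and a KHCO3 work-up returns the route at 11.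

**Further compounds**

F1 | step 3 | methyl 5,6-bis(tert-butyldimethylsilyloxy)-3-(trimethylsilyl)bicyclo[2.2.2]octa-2,5-diene-2-carboxylate (racemic) | COC(=O)C1=C([Si](C)(C)C)C2CCC1C(O[Si](C)(C)C(C)(C)C)=C2O[Si](C)(C)C(C)(C)C
F2 | step 3 | methyl 4,5-bis(tert-butyldimethylsilyloxy)-2-(trimethylsilyl)benzoate | COC(=O)c1cc(O[Si](C)(C)C(C)(C)C)c(O[Si](C)(C)C(C)(C)C)cc1[Si](C)(C)C
F3 | step 4 | methyl 2-bromo-4,5-dihydroxybenzoate | COC(=O)c1cc(O)c(O)cc1Br
F4 | step 4 | methyl 2,3-dibromo-4,5-dihydroxybenzoate | COC(=O)c1cc(O)c(O)c(Br)c1Br
F5 | step 6 | methyl 2,3-dibromo-5-(tert-butyldimethylsilyloxy)-4-[(2,2,2-trichloroethoxy)sulfonyloxy]benzoate | COC(=O)c1cc(O[Si](C)(C)C(C)(C)C)c(OS(=O)(=O)OCC(Cl)(Cl)Cl)c(Br)c1Br
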